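The route rests on forming the C8–C9 bond, which joins the methyl-bearing methine to the quaternary α-carbon of the ring ketone, by a Claisen ring expansion. The target's seven-membered ring hides a γ,δ-unsaturated ketone pattern (C10 ketone, C9, C8, then C7 and C6), so the precursor is a cis-fused 2-alkylidene-5-propenyl oxolane (O bridging C10 and C6) on the cyclopentane. One [3,3] shift opens the oxolane, closes the cycloheptenone, and sets the C9 quaternary centre and C8 from two alkene geometries. Diimide reduction, desilylation and a magnesium-templated retro-aldol/aldol inversion of the C5 carbinol complete the synthesis.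

Key step: step 9

Remark on numbering: cyclopentane C1 (ring-fusion CH), C2 (CH2), C3 (CHOH), C4 (CMe2), C5 (ring-fusion C–OH); seven-membered ring C5, C6, C7, C8 (CHMe), C9 (quaternary), C10 (C=O), C1; side chain C11, C12; butenolide C13–C16.

Assumption: in step 4 the antipode of the chiral chromium ligand is selected for the 6S carbinol; its sense is not predicted here.

Assumption: the Claisen shift can only give the cis-fused ketol, so it is run to set C8, C9 and C1 correctly and to leave C5 epimeric; C5 is inverted in step 12.

Step 1
Reactants: 1 2,2-dimethylcyclopentane-1,3-dione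
Product: 2 (R)-3-hydroxy-2,2-dimethylcyclopentan-1-one
Conditions: (S)-Me-CBS oxazaborolidine (10 mol %), BH3·SMe2 (0.6 equiv), THF, −30 °C
Reagents that add atoms: none
Why: Corey–Bakshi–Shibata reduction desymmetrises the dione; with the quaternary carbon as the large group the (S)-catalyst should give the 3R carbinol, and limiting hydride spares the second carbonyl.

Step 2
Reactants: 2 (R)-3-hydroxy-2,2-dimethylcyclopentan-1-one
Product: 3 (R)-3-(tert-butyldimethylsilyloxy)-2,2-dimethylcyclopentan-1-one
Conditions: TBSOTf, 2,6-lutidine, CH2Cl2, 0 °C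
Reagents that add atoms: tert-butyldimethylsilyl triflate, CC(C)(C)[Si](C)(C)OS(=O)(=O)C(F)(F)F
Why: Silyl ether formation on the hindered secondary alcohol; the bulky ether later shields one face of the ring.

Step 3
Reactants: 3 TBS ether ketone
Product: 4 (R)-4-(tert-butyldimethylsilyloxy)-5,5-dimethylcyclopent-1-en-1-yl triflate
Conditions: KN(SiMe3)2, PhNTf2, THF, −78 °C
Reagents that add atoms: N-phenylbis(trifluoromethanesulfonimide), O=S(=O)(N(c1ccccc1)S(=O)(=O)C(F)(F)F)C(F)(F)F
Why: Enolate O-triflation; only the CH2 side can enolise because the other α-carbon is quaternary.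

Step 4
Reactants: 4 enol triflate; 5 (E)-but-2-enal
Product: 6 (1S,2E)-1-[(4R)-4-(tert-butyldimethylsilyloxy)-5,5-dimethylcyclopent-1-en-1-yl]but-2-en-1-ol
Conditions: CrCl2, Kishi oxazoline–sulfonamide ligand, Et3N, NiCl2 (cat.), THF, 23 °C
Reagents that add atoms: none
Why: Nozaki–Hiyama–Kishi coupling: zerovalent nickel activates the vinyl triflate, transmetalation gives an alkenylchromium species that adds 1,2 to the enal, and the chiral ligand on chromium selects the aldehyde face to set the 6S carbinol.

Step 5
Reactants: 6 dienol
Product: 7 threo epoxy alcohol (C1–C5 oxirane, oxygen trans to the silyl ether)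
Conditions: mCPBA, NaHCO3, CH2Cl2, 0 °C
Reagents that add atoms: 3-chloroperbenzoic acid, OOC(=O)c1cccc(Cl)c1
Why: Prilezhaev epoxidation picks the electron-rich trisubstituted ring alkene over the propenyl group and should enter anti to the bulky C3 silyl ether, which with the 6S carbinol gives the threo epoxy alcohol.

Step 6
Reactants: 7 threo epoxy alcohol; 8 1-propynyllithium
Product: 9 alkynyl diol (C1 propynyl trans to the C5 hydroxyl, cis to the C6 carbinol arm and to the silyl ether)
Conditions: 8 and Et2AlCl premixed (toluene, 0 °C), then 7, 0 → 23 °C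
Reagents that add atoms: none
Why: Alkynylalane opening of the epoxy alcohol (SN2) at the less substituted oxirane carbon C1 with inversion puts the propynyl group trans to the new tertiary C5 hydroxyl.

Step 7
Reactants: 9 alkynyl diol; 10 vinyl bromide
Product: 11 dienyl enol ether (cis-fused 3-oxabicyclo[3.3.0]octane, E enol ether with methyl syn to oxygen, E-propenyl on the convex face cis to the angular hydroxyl)
Conditions: n-BuLi (1 equiv), THF, 0 °C; then Pd(OAc)2 (5 mol %), PPh3, 10, 50 °C
Reagents that add atoms: none
Why: Cyclisation–coupling of an acetylenic alkoxide: the vinylpalladium bromide activates the alkyne, the secondary C6 alkoxide attacks C10 anti (5-exo-dig) and reductive elimination joins vinyl to C9 trans to oxygen; the tertiary hydroxyl is trans to the alkyne and cannot close.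

Step 8
Reactants: 11 dienyl enol ether; 12 4-bromofuran-2(5H)-one
Product: 14 Claisen substrate (E enol ether carrying the complete butenolide side chain), via alkylborane 13 (not isolated)
Conditions: 9-BBN, THF, 0 → 23 °C; then 12, PdCl2(dppf) (cat.), AsPh3, K3PO4 (aq), DMF, 23 °C
Reagents that add atoms: none
Why: Hydroboration with 9-BBN is selective for the only monosubstituted alkene, and B-alkyl Suzuki–Miyaura coupling with the vinylogous acyl bromide installs the butenolide under basic conditions that preserve the acid-labile enol ether.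

Step 9
Reactants: 14 Claisen substrate
Product: 15 cis-fused cyclohept-4-enone (C8, C9, C1, C3 as in the target; C5 epimeric; C6=C7 alkene)
Conditions: toluene, 2,6-di-tert-butyl-4-methylpyridine (0.2 equiv), 175 °C, sealed tube, base-washed glass
Reagents that add atoms: none
Why: Thermal [3,3]-sigmatropic (Claisen) rearrangement of the allyl vinyl ether C9=C10–O–C6–C7=C8: the C6–O bond breaks while C8–C9 forms and C10 becomes the ketone. The closest known reaction type is the Claisen ring expansion of 2-alkylidene-5-alkenyltetrahydrofurans to cyclohept-4-enones. The seven-membered ring closes through a chair-like six-membered pericyclic array bridged by C1–C5 (a bicyclo[3.2.1]-like transition state, the only topology the two-atom bridge allows for a cis ring alkene), with net two-carbon expansion of the oxolane. C9 is controlled by the E enol ether (the methyl syn to oxygen goes axial, the chain equatorial) and C8 by the E-propenyl group (methyl equatorial), so the two methyls come out cis; the face is fixed by C6, whose propenyl group sits on the convex face cis to the C5 hydroxyl, so the axial C8–H meets only OH and H. The step needs the shift to outrun acid-catalysed migration of the exocyclic enol ether double bond into the ring, which the hindered base, base-washed glass and the already saturated side chain (no diene for a [1,5]-hydrogen shift) should secure. The C5 carbinol necessarily emerges cis-fused and is corrected in step 12.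

Step 10
Reactants: 15 cyclohept-4-enone
Product: 16 saturated cis-fused ketol TBS ether
Conditions: 2-nitrobenzenesulfonylhydrazide, Et3N, CH2Cl2, 23 °C
Reagents that add atoms: none
Why: Diimide reduction (concerted syn delivery of H2) prefers the cis-disubstituted ring alkene to the trisubstituted, conjugated butenolide alkene and creates no stereocentre.

Step 11
Reactants: 16 saturated ketol TBS ether
Product: 17 C5 epimer of the target (cis-fused diol ketol)
Conditions: HF·pyridine, THF, 0 → 23 °C
Reagents that add atoms: none
Why: Fluoride-driven silyl ether cleavage under buffered, non-basic conditions should leave the β-ketol and the butenolide untouched.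

Step 12
Reactants: 17 C5 epimer of the target
Product: 19 CNP0077405.1, via ten-membered diketone 18 (not isolated)
Conditions: MgBr2·OEt2 (3 equiv), Et3N (3 equiv), CH2Cl2, 23 → 40 °C
Reagents that add atoms: none
Why: Retro-aldol/transannular aldol equilibration through the magnesium enolate of cyclodecane-1,6-dione 18 breaks and re-forms the C1–C5 bond; only the target places O3, O5 and the C10 carbonyl on one face of the cyclopentane for tridentate magnesium chelation, so C5 and C1 should settle in the target configuration while C3, C8 and C9 cannot change.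

Compound list

1 | 2,2-dimethylcyclopentane-1,3-dione | CC1(C)C(=O)CCC1=O | starting material
2 | (R)-3-hydroxy-2,2-dimethylcyclopentan-1-one | O=C1CC[C@@H](O)C1(C)C | intermediate
3 | (R)-3-(tert-butyldimethylsilyloxy)-2,2-dimethylcyclopentan-1-one | O=C1CC[C@@H](O[Si](C)(C)C(C)(C)C)C1(C)C | intermediate
4 | (R)-4-(tert-butyldimethylsilyloxy)-5,5-dimethylcyclopent-1-en-1-yl trifluoromethanesulfonate | FC(F)(F)S(=O)(=O)OC1=CC[C@@H](O[Si](C)(C)C(C)(C)C)C1(C)C | intermediate
5 | (E)-but-2-enal | C/C=C/C=O | starting material
6 | (1S,2E)-1-[(4R)-4-(tert-butyldimethylsilyloxy)-5,5-dimethylcyclopent-1-en-1-yl]but-2-en-1-ol | C/C=C/[C@H](O)C1=CC[C@@H](O[Si](C)(C)C(C)(C)C)C1(C)C | intermediate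
7 | threo epoxy alcohol: C1–C5 oxirane of 6, oxirane oxygen trans to the silyl ether | C/C=C/[C@H](O)[C@@]12O[C@@H]1C[C@@H](O[Si](C)(C)C(C)(C)C)C2(C)C | intermediate
8 | 1-propynyllithium | [Li]C#CC | starting material
9 | alkynyl diol: C5 tertiary alcohol bearing the (E)-1-hydroxybut-2-enyl arm, C1 propynyl trans to C5–OH and cis to the silyl ether | C/C=C/[C@H](O)[C@@]1(O)[C@@H](C#CC)C[C@@H](O[Si](C)(C)C(C)(C)C)C1(C)C | intermediate
10 | vinyl bromide | C=CBr | starting material
11 | dienyl enol ether: cis-fused 3-oxabicyclo[3.3.0]octane with (E)-but-3-en-2-ylidene at C10, (E)-propenyl at C6 cis to the angular C5 hydroxyl, silyl ether at C3 | C/C=C/[C@@H]1O/C(=C(\C)C=C)[C@H]3C[C@@H](O[Si](C)(C)C(C)(C)C)C(C)(C)[C@@]13O | intermediate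
12 | 4-bromofuran-2(5H)-one | O=C1C=C(Br)CO1 | starting material
13 | B-alkyl-9-BBN adduct of 11 (boron on C12) | C/C=C/[C@@H]1O/C(=C(\C)CCB4C5CCCC4CCC5)[C@H]3C[C@@H](O[Si](C)(C)C(C)(C)C)C(C)(C)[C@@]13O | intermediate (not isolated)
14 | Claisen substrate: E enol ether with methyl syn to oxygen and the 2-(5-oxo-2,5-dihydrofuran-3-yl)ethyl chain anti | C/C=C/[C@@H]1O/C(=C(\C)CCC2=CC(=O)OC2)[C@H]3C[C@@H](O[Si](C)(C)C(C)(C)C)C(C)(C)[C@@]13O | intermediate
15 | cis-fused cyclohept-4-enone (Claisen product, 5-epi, C6=C7) | C[C@@H]1C=C[C@@]2(O)[C@H](C[C@@H](O[Si](C)(C)C(C)(C)C)C2(C)C)C(=O)[C@@]1(C)CCC1=CC(=O)OC1 | intermediate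
16 | saturated cis-fused ketol TBS ether (5-epi) | C[C@@H]1CC[C@@]2(O)[C@H](C[C@@H](O[Si](C)(C)C(C)(C)C)C2(C)C)C(=O)[C@@]1(C)CCC1=CC(=O)OC1 | intermediate
17 | C5 epimer of the target (1S,3R,5R,8R,9S) | C[C@@H]1CC[C@@]2(O)[C@H](C[C@@H](O)C2(C)C)C(=O)[C@@]1(C)CCC1=CC(=O)OC1 | intermediate
18 | ten-membered diketone (cyclodecane-1,6-dione from C1–C5 retro-aldol) | O=C1CC[C@@H](C)[C@](C)(CCC2=CC(=O)OC2)C(=O)CC[C@@H](O)C1(C)C | intermediate (not isolated)
19 | CNP0077405.1 (1S,3R,5S,8R,9S) | C[C@@H]1CC[C@]2(O)[C@H](C[C@@H](O)C2(C)C)C(=O)[C@@]1(C)CCC1=CC(=O)OC1 | target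

Total step count: 12. Longest linear sequence: 12 steps (from 1).

Steps most likely to fail

Step 12. The equilibration may stall because the tertiary alkoxide is not formed under the mild amine base. It may also drain into loss of water (E1cB) or into the other transannular aldol (C6 enolate onto C10) once proton transfer between the two ketones sets in. The fallback sets out from 16 and returns at 19. Burgess reagent (toluene, 50 °C) removes the C5 hydroxyl with the cis C1 hydrogen by syn elimination to give the ring-fusion enone F1. HF·pyridine frees the C3 hydroxyl to give the hydroxy enone F2. t-BuOOLi (from t-BuOOH and n-BuLi, THF, −20 °C) then epoxidises the enone in a hydroxyl-directed nucleophilic epoxidation on the face of the C3 hydroxyl, giving the epoxy ketone F3. SmI2 (THF/MeOH, −78 °C) cleaves the C1–O bond of the α,β-epoxy ketone; protonation of the enolate and brief Et3N equilibration of the enolisable C1 should give 19.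

Step 9. Acid-catalysed migration of the exocyclic enol ether double bond into the ring, or thermal degradation of the butenolide-bearing substrate, may win before the barrier of the bridged transition state is crossed. The fallback sets out from 11 and returns at 15. Al(i-Bu)3 (CH2Cl2, 23 °C) promotes the same [3,3] shift on the butenolide-free dienyl ether at room temperature and reduces the new ketone in the flask, giving the cycloheptenol F4 (C10 carbinol, either epimer). 9-BBN then adds to the vinyl group to give the alkylborane F5, and Suzuki–Miyaura coupling with 12 as in step 8 gives the butenolide alcohol F6. Dess–Martin periodinane oxidises the secondary C10 carbinol (the tertiary C5 hydroxyl is inert) to 15.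

Step 4. Catalyst control at the new carbinol may be weak (poor facial selectivity on the aldehyde). That would feed the C6 epimer, whose oxolane carries the propenyl group on the concave face and cannot reach the chair array. The fallback sets out from 4 and returns at 9. Ligand-free Nozaki–Hiyama–Kishi coupling (CrCl2, NiCl2 cat., DMF) gives 6 together with its C6 epimer, the 6R dienol F7. The mixture is carried through steps 5 and 6, giving alongside 7 and 9 the epimeric epoxy alcohol F8 and the epimeric alkynyl diol F9. MnO2 (CH2Cl2) oxidises both allylic carbinols to the single α-hydroxy enone F10. Zn(BH4)2 (Et2O, −30 °C) reduces it under chelation control, hydride entering from the C1 side away from the gem-dimethyl carbon, to give 9.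

Further compounds

F1 | step 12 | ring-fusion enone (C1=C5) TBS ether | C[C@@H]1CCC2=C(C[C@@H](O[Si](C)(C)C(C)(C)C)C2(C)C)C(=O)[C@@]1(C)CCC1=CC(=O)OC1
F2 | step 12 | hydroxy enone (free C3–OH) | C[C@@H]1CCC2=C(C[C@@H](O)C2(C)C)C(=O)[C@@]1(C)CCC1=CC(=O)OC1
F3 | step 12 | C1–C5 epoxy ketone, oxirane oxygen cis to C3–OH | C[C@@H]1CC[C@]23O[C@]2(C[C@@H](O)C3(C)C)C(=O)[C@@]1(C)CCC1=CC(=O)OC1
F4 | step 9 | cycloheptenol with C9 vinyl (C10 carbinol, either epimer) | C[C@@H]1C=C[C@@]2(O)[C@H](C[C@@H](O[Si](C)(C)C(C)(C)C)C2(C)C)C(O)[C@@]1(C)C=C
F5 | step 9 | B-alkyl-9-BBN adduct of F4 | C[C@@H]1C=C[C@@]2(O)[C@H](C[C@@H](O[Si](C)(C)C(C)(C)C)C2(C)C)C(O)[C@@]1(C)CCB1C2CCCC1CCC2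
F6 | step 9 | cycloheptenol carrying the butenolide chain | C[C@@H]1C=C[C@@]2(O)[C@H](C[C@@H](O[Si](C)(C)C(C)(C)C)C2(C)C)C(O)[C@@]1(C)CCC1=CC(=O)OC1
F7 | step 4 | 6R dienol (C6 epimer of 6) | C/C=C/[C@@H](O)C1=CC[C@@H](O[Si](C)(C)C(C)(C)C)C1(C)C
F8 | step 4 | C6-epimeric epoxy alcohol | C/C=C/[C@@H](O)[C@@]12O[C@@H]1C[C@@H](O[Si](C)(C)C(C)(C)C)C2(C)C
F9 | step 4 | C6-epimeric alkynyl diol | C/C=C/[C@@H](O)[C@@]1(O)[C@@H](C#CC)C[C@@H](O[Si](C)(C)C(C)(C)C)C1(C)C
F10 | step 4 | α-hydroxy enone (C6 ketone) | C/C=C/C(=O)[C@@]1(O)[C@@H](C#CC)C[C@@H](O[Si](C)(C)C(C)(C)C)C1(C)C
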